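The rate constants are hidden, so the amber run has to stand in for them.

in all of them: D 0.0146 M

| flask | E | temperature | remark | time |
|---|---|---|---|---|
| amber | 1.5 M | 25 °C | run made earlier |  |
| east | 0.73 M | 25 °C |  | 4.0 d |
| south-west | 0.73 M | −15 °C |  | 4.0 d |
| south-east | 0.73 M | 5 °C |  | 4.0 d |

- amber (time / h: L / %, X / %, J / %): 1.50: 2, 1, 0; 2.50: 11, 0, 2; 4.00: 10, 5, 2; 5.00: 16, 8, 3; 8.00: 25, 12, 0; 12.0: 30, 18, 1; 20.0: 31, 24, 0

(each reading ± 1.5 percentage points)

- percentages count the E that a species holds: one Z counts as two
- steps thought possible: Q + D -> J; E -> G; 2 E -> Z; E -> Q; Q <-> X; Q <-> L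
- the earlier runs do not show what temperature does; that part of a forecast is a guess

* the best flask by share of L in all that became L or X or J; "all alike" if 1.5 percentage points covers them all (east / south-west / south-east / all alike)
* share of L in all that became L or X or J, east
* share of L in all that became L or X or J, south-west
* share of L in all that became L or X or J, south-east

1. The carried quantity. Summed over the first 4 readings, up to 5.00 h, amber gives the early share, the part of L in L plus X, of 73.6%. It is a reading with scatter, and it marks L as the product of kinetic control.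

2. Time. At its last reading, 20.0 h, amber reads L at 56.4% of L plus X, less than the early share. So in amber standing lowers the share, and east, which stands longer at 4.0 d, is expected lower still.

3. Amount of E. The flasks hold about half of amber's E. One D goes into each J, so J can reach at most c(D)/c(E), which is 2.00% of the E here and 0.973% in amber.

4. D as a correction. With w the percent standing in L plus X, and L and X still in the early share, the share asked is the early share times w/(w + J). J stands under the ceiling of step 3, so this correction is small where w lies far above that ceiling.

5. Temperature. Amber says nothing here, so this part is a guess: a colder flask stands earlier on the same course. South-west, colder than south-east, is therefore placed first, near the early share, then south-east, then east.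

The forecast parts from this reckoning at the top. It names south-east, with east 35% (22% to 50%), south-west 52% (35% to 66%) and south-east 57% (45% to 66%), and says of south-west that “J takes a large share”.

    Q + D → J (k = 7.80 × 10⁻⁵ L mol⁻¹ s⁻¹, Ea = 83.0 kJ mol⁻¹)
    E → G (k = 2.10 × 10⁻⁸ s⁻¹, Ea = 124 kJ mol⁻¹)
    2 E → Z (k = 6.40 × 10⁻⁶ L mol⁻¹ s⁻¹, Ea = 88.0 kJ mol⁻¹)
    E → Q (k = 1.50 × 10⁻⁴ s⁻¹, Ea = 97.0 kJ mol⁻¹)
    Q ⇌ X (K = 4.00, k = 8.10 × 10⁻⁶ s⁻¹, Ea = 97.0 kJ mol⁻¹, ΔH = −40.0 kJ mol⁻¹)
    Q ⇌ L (K = 0.790, k = 2.10 × 10⁻⁵ s⁻¹, Ea = 94.0 kJ mol⁻¹, ΔH = −2.00 kJ mol⁻¹)
    (constants at 25 °C)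

South-west comes out best at 69.9%, above south-east at 66.5% and east at 21.7%. At 4.00 d south-west holds L 0.116%, X 0.0372% and J 0.0125%, far less J than the ceiling of 2.00%. The early share with its correction gives 68.0% there. A neighbour flask, south-west with 0.058 M of D, holds the same L and X but J 0.0496%, so the correction gives 55.5%, and that flask gives 57.1%.

(The runs were computed with constants of no real substance, and the scatter is random.)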